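**Retrosynthetic overview**
1. Tetronic acid, the only ring built and closed last: the C5–O bond and the C5 stereocentre come from a reagent-controlled γ-hydroxylation of a β-keto ester dianion, and the new alkoxide then lactonises onto the methyl ester.
2. The keto ester comes from γ-alkylation of the methyl 2-methylacetoacetate dianion with a (Z)-allylic bromide.
3. The 2Z alkene comes from a β-oxido ylide olefination of an aldehyde (ethylidene ylide, then formaldehyde); the aldehyde is unmasked from the terminal epoxide of a geranyl unit, whose E alkene is bought in.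
4. Both furan rings are bought preformed as furan-3-ylmethanol; one is joined to the geranyl unit by copper-catalysed Grignard allylation, the second by C–H borylation and Suzuki benzylation.
5. Ring order: furans (preformed) → oxirane (transient aldehyde mask) → tetronic acid.

Assumption: the target is taken as drawn (5R; side chain 2Z,6E), and the facial sense of the oxaziridine in step 9 is assigned by analogy with Z-enolates of aryl alkyl ketones, to be confirmed on the first run (the mirror-image reagent is equally available).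

**Step 1**
Reactants: 1 furan-3-ylmethanol
Product: 2 3-(chloromethyl)furan
Conditions: SOCl2, pyridine, Et2O, 0 °C
Reagents that add atoms: thionyl chloride, O=S(Cl)Cl
Why: Chlorodehydroxylation of a primary furylmethyl alcohol through its chlorosulfite (SN2 with chloride); no stereocentre is involved.

**Step 2**
Reactants: 3 geranyl chloride, (2E)-1-chloro-3,7-dimethylocta-2,6-diene
Product: 4 3-[(3E)-5-chloro-3-methylpent-3-en-1-yl]-2,2-dimethyloxirane (racemic at the oxirane carbon)
Conditions: mCPBA (1.0 equiv), NaHCO3, CH2Cl2, 0 °C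
Reagents that add atoms: 3-chloroperbenzoic acid, OOC(=O)c1cccc(Cl)c1
Why: Prilezhaev epoxidation is selective for the electron-rich 6,7-alkene because the 2,3-alkene is deactivated by the allylic chloride; the racemic oxirane carbon is excised in step 5.

**Step 3**
Reactants: 2 3-(chloromethyl)furan; 4 3-[(3E)-5-chloro-3-methylpent-3-en-1-yl]-2,2-dimethyloxirane
Product: 6 3-[(3E)-6-(3,3-dimethyloxiran-2-yl)-4-methylhex-3-en-1-yl]furan, via furan-3-ylmethylmagnesium chloride 5 (not isolated)
Conditions: Mg, THF, 0 °C; then 4, Li2CuCl4 (3 mol %), THF, −20 to 0 °C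
Reagents that add atoms: none
Why: Copper-catalysed Grignard–allylic chloride cross-coupling (Kochi type) proceeds by SN2 at the primary allylic carbon with retention of the E geometry, and the trisubstituted oxirane is inert at or below 0 °C.

**Step 4**
Reactants: 6 3-[(3E)-6-(3,3-dimethyloxiran-2-yl)-4-methylhex-3-en-1-yl]furan; 2 3-(chloromethyl)furan
Product: 8 3-({4-[(3E)-6-(3,3-dimethyloxiran-2-yl)-4-methylhex-3-en-1-yl]furan-2-yl}methyl)furan, via furyl pinacol boronate 7 (not isolated)
Conditions: B2pin2, [Ir(OMe)(cod)]2 (1.5 mol %), 4,4′-di-tert-butyl-2,2′-bipyridine (3 mol %), THF, rt; then 2, Pd(OAc)2 (3 mol %), SPhos (6 mol %), K3PO4, THF–H2O, 45 °C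
Reagents that add atoms: none
Why: Sterically controlled iridium-catalysed C–H borylation (Hartwig–Miyaura) takes the furan α-position remote from the 3-alkyl group, and Suzuki–Miyaura sp2–sp3 coupling with the benzylic-type chloride gives the 2,4-disubstituted furan.

**Step 5**
Reactants: 8 3-({4-[(3E)-6-(3,3-dimethyloxiran-2-yl)-4-methylhex-3-en-1-yl]furan-2-yl}methyl)furan
Product: 9 (4E)-7-[5-(furan-3-ylmethyl)furan-3-yl]-4-methylhept-4-enal
Conditions: H5IO6 (1.2 equiv), THF–Et2O, 0 °C, 30 min
Reagents that add atoms: none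
Why: Acid-mediated epoxide hydration followed by periodate glycol cleavage (Malaprade type) excises acetone and unmasks the aldehyde, while the alkenes and furans are not attacked by periodate at 0 °C.

**Step 6**
Reactants: 9 (4E)-7-[5-(furan-3-ylmethyl)furan-3-yl]-4-methylhept-4-enal
Product: 12 (2Z,6E)-9-[5-(furan-3-ylmethyl)furan-3-yl]-2,6-dimethylnona-2,6-dien-1-ol, via lithium betaine 10 (not isolated), via β-oxido ylide 11 (not isolated)
Conditions: EtPPh3Br, n-BuLi, THF, 0 °C; 9, −78 °C; n-BuLi (1.0 equiv), −78 to −25 °C; (CH2O)n, 0 °C to rt; H2O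
Reagents that add atoms: ethyltriphenylphosphonium bromide, CC[P+](c1ccccc1)(c1ccccc1)c1ccccc1.[Br-]; paraformaldehyde (as formaldehyde), C=O
Why: Corey–Schlosser β-oxido ylide olefination: the betaine is deprotonated, the ylide carbon is trapped by formaldehyde, and loss of Ph3PO through the original aldehyde oxygen places CH2OH cis to the chain, which sets the 2Z alkene.

**Step 7**
Reactants: 12 (2Z,6E)-9-[5-(furan-3-ylmethyl)furan-3-yl]-2,6-dimethylnona-2,6-dien-1-ol
Product: 13 3-({4-[(3E,7Z)-9-bromo-4,8-dimethylnona-3,7-dien-1-yl]furan-2-yl}methyl)furan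
Conditions: CBr4, PPh3, CH2Cl2, −20 to 0 °C; used at once
Reagents that add atoms: carbon tetrabromide, BrC(Br)(Br)Br
Why: Appel bromination displaces the alkoxyphosphonium by SN2 at the primary allylic carbon without allylic shift, so the Z geometry is kept at low temperature.

**Step 8**
Reactants: 13 3-({4-[(3E,7Z)-9-bromo-4,8-dimethylnona-3,7-dien-1-yl]furan-2-yl}methyl)furan; 14 methyl 2-methyl-3-oxobutanoate
Product: 16 methyl (6Z,10E)-13-[5-(furan-3-ylmethyl)furan-3-yl]-2,6,10-trimethyl-3-oxotrideca-6,10-dienoate (C2 stereolabile, mixture), via acetoacetate dianion 15 (not isolated)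
Conditions: 14, NaH, THF, 0 °C; n-BuLi, 0 °C; then 13, 0 °C to rt; aq. HCl
Reagents that add atoms: none
Why: Weiler dianion alkylation: the γ-carbanion is the more nucleophilic terminus and displaces the allylic bromide by SN2, and the C2 epimers do not matter because C2 becomes sp2 in the target.

**Step 9**
Reactants: 16 methyl (6Z,10E)-13-[5-(furan-3-ylmethyl)furan-3-yl]-2,6,10-trimethyl-3-oxotrideca-6,10-dienoate
Product: 19 (5R)-5-[(2Z,6E)-9-[5-(furan-3-ylmethyl)furan-3-yl]-2,6-dimethylnona-2,6-dien-1-yl]-4-hydroxy-3-methylfuran-2(5H)-one, via keto ester dianion 17 (not isolated), via hydroxy keto ester salt 18 (not isolated)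
Conditions: NaH (1.05 equiv), THF, 0 °C; n-BuLi (1.05 equiv), 0 to −78 °C; (−)-[(8,8-dichlorocamphoryl)sulfonyl]oxaziridine (1.1 equiv), −78 °C, 1 h; then rt, 2 h; 1 M HCl, 0 °C
Reagents that add atoms: (−)-[(8,8-dichlorocamphoryl)sulfonyl]oxaziridine (from (1R)-(−)-10-camphorsulfonic acid), CC1(C)[C@H]2CC[C@@]13CS(=O)(=O)N4O[C@]34C2(Cl)Cl
Why: Proposed new method: reagent-controlled asymmetric γ-hydroxylation of a β-keto ester 1,3-dianion coupled to lactonisation in the same flask; the dianion reacts only at its more basic γ-carbon (as in step 8), this carbanion attacks the oxaziridine oxygen in an SN2-type open transition state so that the C5–O bond and the C5 stereocentre form together, the dichlorocamphor sultam shields one face of the chelated Z-configured enolate terminus (R expected with this reagent enantiomer), the γ-alkoxide then closes onto the methyl ester (5-exo-trig acyl substitution) to give the tetronate, which is not deprotonated at C5 by the bases left, and alkenes and furans are inert to N-sulfonyloxaziridines at −78 °C; the closest known reaction type is the Davis asymmetric hydroxylation of ketone mono-enolates, which has not been shown at the γ-terminus of a dianion or coupled to tetronic acid formation.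

**Compound list**
1 | furan-3-ylmethanol | OCc1ccoc1 | starting material
2 | 3-(chloromethyl)furan | ClCc1ccoc1 | intermediate
3 | geranyl chloride, (2E)-1-chloro-3,7-dimethylocta-2,6-diene | ClC/C=C(\C)CCC=C(C)C | starting material
4 | 3-[(3E)-5-chloro-3-methylpent-3-en-1-yl]-2,2-dimethyloxirane (racemic) | CC1(C)OC1CC/C(C)=C/CCl | intermediate
5 | (furan-3-ylmethyl)magnesium chloride | Cl[Mg]Cc1ccoc1 | intermediate (not isolated)
6 | 3-[(3E)-6-(3,3-dimethyloxiran-2-yl)-4-methylhex-3-en-1-yl]furan (racemic) | CC1(C)OC1CC/C(C)=C/CCc1ccoc1 | intermediate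
7 | 2-{4-[(3E)-6-(3,3-dimethyloxiran-2-yl)-4-methylhex-3-en-1-yl]furan-2-yl}-4,4,5,5-tetramethyl-1,3,2-dioxaborolane (racemic) | CC1(C)OC1CC/C(C)=C/CCc1coc(B2OC(C)(C)C(C)(C)O2)c1 | intermediate (not isolated)
8 | 3-({4-[(3E)-6-(3,3-dimethyloxiran-2-yl)-4-methylhex-3-en-1-yl]furan-2-yl}methyl)furan (racemic) | CC1(C)OC1CC/C(C)=C/CCc1coc(Cc2ccoc2)c1 | intermediate
9 | (4E)-7-[5-(furan-3-ylmethyl)furan-3-yl]-4-methylhept-4-enal | O=CCC/C(C)=C/CCc1coc(Cc2ccoc2)c1 | intermediate
10 | [(6E)-9-[5-(furan-3-ylmethyl)furan-3-yl]-3-(lithiooxy)-6-methylnon-6-en-2-yl]triphenylphosphonium bromide (lithium betaine, racemic) | [Br-].[Li]OC(CC/C(C)=C/CCc1coc(Cc2ccoc2)c1)C(C)[P+](c1ccccc1)(c1ccccc1)c1ccccc1 | intermediate (not isolated)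
11 | lithium (6E)-9-[5-(furan-3-ylmethyl)furan-3-yl]-6-methyl-2-(triphenyl-λ5-phosphanylidene)non-6-en-3-olate (β-oxido ylide, racemic) | [Li]OC(CC/C(C)=C/CCc1coc(Cc2ccoc2)c1)C(C)=P(c1ccccc1)(c1ccccc1)c1ccccc1 | intermediate (not isolated)
12 | (2Z,6E)-9-[5-(furan-3-ylmethyl)furan-3-yl]-2,6-dimethylnona-2,6-dien-1-ol | OC/C(C)=C\CC/C(C)=C/CCc1coc(Cc2ccoc2)c1 | intermediate
13 | 3-({4-[(3E,7Z)-9-bromo-4,8-dimethylnona-3,7-dien-1-yl]furan-2-yl}methyl)furan | BrC/C(C)=C\CC/C(C)=C/CCc1coc(Cc2ccoc2)c1 | intermediate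
14 | methyl 2-methyl-3-oxobutanoate | COC(=O)C(C)C(C)=O | starting material
15 | sodium lithium dianion of methyl 2-methyl-3-oxobutanoate | [Na+].[Li+].COC([O-])=C(C)C(=C)[O-] | intermediate (not isolated)
16 | methyl (6Z,10E)-13-[5-(furan-3-ylmethyl)furan-3-yl]-2,6,10-trimethyl-3-oxotrideca-6,10-dienoate | COC(=O)C(C)C(=O)CC/C(C)=C\CC/C(C)=C/CCc1coc(Cc2ccoc2)c1 | intermediate
17 | sodium lithium 1,3-dianion of 16 | [Na+].[Li+].COC([O-])=C(C)C([O-])=CC/C(C)=C\CC/C(C)=C/CCc1coc(Cc2ccoc2)c1 | intermediate (not isolated)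
18 | methyl (4R,6Z,10E)-13-[5-(furan-3-ylmethyl)furan-3-yl]-4-hydroxy-2,6,10-trimethyl-3-oxotrideca-6,10-dienoate (formed as its sodium lithium salt, drawn neutral) | COC(=O)C(C)C(=O)[C@H](O)C/C(C)=C\CC/C(C)=C/CCc1coc(Cc2ccoc2)c1 | intermediate (not isolated)
19 | (5R)-5-[(2Z,6E)-9-[5-(furan-3-ylmethyl)furan-3-yl]-2,6-dimethylnona-2,6-dien-1-yl]-4-hydroxy-3-methylfuran-2(5H)-one | CC1=C(O)[C@@H](C/C(C)=C\CC/C(C)=C/CCc2coc(Cc3ccoc3)c2)OC1=O | target

**Step count**
Total steps: 9. Longest linear sequence: 8 (3 → 4 → 6 → 8 → 9 → 12 → 13 → 16 → 19; the branch 1 → 2 joins at steps 3 and 4).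

**Steps most likely to fail, with fallbacks**

Step 9 (the proposed new step). The risks are low or reversed enantioselectivity, competing hydroxylation at C2, and slow ring closure. The fallback uses only known chemistry, sets out from aldehyde 9 and comes back at target 19. Aldehyde 9 is treated with the α-iodo ylide Ph3P=C(I)CH3 (from ethyltriphenylphosphonium iodide, n-BuLi, I2, then NaHMDS, THF, −78 °C; Stork–Zhao-type olefination) to give the (Z)-vinyl iodide 3-({4-[(3E,7Z)-8-iodo-4-methylnona-3,7-dien-1-yl]furan-2-yl}methyl)furan F1. Iodine–lithium exchange (t-BuLi, Et2O, −78 °C), transmetalation with MgBr2·OEt2 and CuI-catalysed opening of commercial methyl (R)-glycidate (COC(=O)[C@H]1CO1) at its CH2 carbon at −40 °C gives methyl (2R,4Z,8E)-11-[5-(furan-3-ylmethyl)furan-3-yl]-2-hydroxy-4,8-dimethylundeca-4,8-dienoate F2, with the stereocentre taken from the chiral pool and the alkene geometry retained. Acylation with propanoic anhydride, DMAP and pyridine gives methyl (2R,4Z,8E)-11-[5-(furan-3-ylmethyl)furan-3-yl]-4,8-dimethyl-2-(propanoyloxy)undeca-4,8-dienoate F3. Dieckmann cyclisation of F3 (LiHMDS, THF, −78 to 0 °C, then acid) closes the tetronic acid and delivers 19.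

Step 6 (β-oxido ylide olefination). The risks are incomplete betaine deprotonation, E/Z leakage, and lithiation of a furan by excess base. The fallback sets out from aldehyde 9 and comes back at alcohol 12. Still–Gennari olefination of 9 with methyl 2-[bis(2,2,2-trifluoroethoxy)phosphoryl]propanoate (KHMDS, 18-crown-6, THF, −78 °C) gives methyl (2Z,6E)-9-[5-(furan-3-ylmethyl)furan-3-yl]-2,6-dimethylnona-2,6-dienoate F4, and DIBAL-H (CH2Cl2, −78 °C) reduces F4 to 12.

Step 4 (C–H borylation and Suzuki benzylation). The risks are borylation next to the alkyl group instead of at the remote α-position, and protodeboronation of the 2-furyl boronate. The fallback builds the bis-furan with fixed regiochemistry before the allylic coupling; it sets out from chloride 2 and comes back at 8, bypassing 6 and 7. Zinc insertion into 2 (Zn, LiCl, THF) gives (furan-3-ylmethyl)zinc chloride F5. Negishi coupling of F5 with commercial methyl 5-bromofuran-3-carboxylate (Pd(PPh3)4, THF, 50 °C) gives methyl 5-(furan-3-ylmethyl)furan-3-carboxylate F6. LiAlH4 (Et2O, 0 °C) gives [5-(furan-3-ylmethyl)furan-3-yl]methanol F7. SOCl2 and pyridine give 4-(chloromethyl)-2-(furan-3-ylmethyl)furan F8. Magnesium in THF gives {[5-(furan-3-ylmethyl)furan-3-yl]methyl}magnesium chloride F9, which is coupled with epoxy chloride 4 under Li2CuCl4 catalysis, as in step 3, to give 8.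

**Further compounds**
F1 | step 9 | 3-({4-[(3E,7Z)-8-iodo-4-methylnona-3,7-dien-1-yl]furan-2-yl}methyl)furan | I/C(C)=C\CC/C(C)=C/CCc1coc(Cc2ccoc2)c1
F2 | step 9 | methyl (2R,4Z,8E)-11-[5-(furan-3-ylmethyl)furan-3-yl]-2-hydroxy-4,8-dimethylundeca-4,8-dienoate | COC(=O)[C@H](O)C/C(C)=C\CC/C(C)=C/CCc1coc(Cc2ccoc2)c1
F3 | step 9 | methyl (2R,4Z,8E)-11-[5-(furan-3-ylmethyl)furan-3-yl]-4,8-dimethyl-2-(propanoyloxy)undeca-4,8-dienoate | COC(=O)[C@H](OC(=O)CC)C/C(C)=C\CC/C(C)=C/CCc1coc(Cc2ccoc2)c1
F4 | step 6 | methyl (2Z,6E)-9-[5-(furan-3-ylmethyl)furan-3-yl]-2,6-dimethylnona-2,6-dienoate | COC(=O)/C(C)=C\CC/C(C)=C/CCc1coc(Cc2ccoc2)c1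
F5 | step 4 | (furan-3-ylmethyl)zinc chloride | Cl[Zn]Cc1ccoc1
F6 | step 4 | methyl 5-(furan-3-ylmethyl)furan-3-carboxylate | COC(=O)c1coc(Cc2ccoc2)c1
F7 | step 4 | [5-(furan-3-ylmethyl)furan-3-yl]methanol | OCc1coc(Cc2ccoc2)c1
F8 | step 4 | 4-(chloromethyl)-2-(furan-3-ylmethyl)furan | ClCc1coc(Cc2ccoc2)c1
F9 | step 4 | {[5-(furan-3-ylmethyl)furan-3-yl]methyl}magnesium chloride | Cl[Mg]Cc1coc(Cc2ccoc2)c1
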